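**Plan**

1. The retrosynthesis first cuts three ethers (C5–OMe, C7–OBn, C6'–OEt) and the C1'–isobutyryl bond. Ring A is then cut across C2'–C3' and C4'–C5' (and C1'–C2') into a methyl ynol ether carried by ring B and 3-ethoxy-2-methylcyclobutenone.
2. The feature that allows this: ring A has its single methyl ether on C4', between the bridge-bearing C3' and the methyl-bearing C5' and meta to the C2' hydroxyl. A 1-methoxyalkyne (C3', C4') and a vinylketene (C2', C5', C6', C1') join in exactly this pattern.
3. The ynol ether is cut at its CH2–C(sp) bond into a benzylic bromide and a methoxyethynylstannane. The chromanone is cut at C4–C4a and O1–C2 into a formylated methylphloroglucinol and 3-methylbut-2-enoic acid.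
4. Forward: the benzene ring of ring B is bought, its pyranone ring is closed in step 3, ring A is built in step 10, and an acylation and one global dealkylation finish the synthesis.
5. The target has no stereocentre. The control needed is regiochemical: the para-O-methylation of step 2 leaves only one oxygen able to close the pyranone ring, and the polarity of the ynol ether fixes the substitution pattern of ring A in step 10.

Key step: step 10

Remark: ring A atoms carry primed locants (C1' acyl carbon, C3' bridge carbon, C4' methoxy carbon); ketene gas is assumed to be made by cracking commercial diketene.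

**Step 1**
Reactants: 1 2,4,6-trihydroxytoluene
Product: 3 2,4,6-trihydroxy-3-methylbenzaldehyde, via iminium chloride 2 (not isolated)
Conditions: POCl3, DMF, EtOAc, 0 °C to rt; then H2O, 60 °C
Reagents that add atoms: N,N-dimethylformamide, CN(C)C=O; water, O
Why: Vilsmeier–Haack formylation of an electron-rich phloroglucinol whose two unsubstituted ring carbons are equivalent can give only one mono-aldehyde, and precipitation of the iminium salt 2 should hold back a second formylation.

**Step 2**
Reactants: 3 2,4,6-trihydroxy-3-methylbenzaldehyde
Product: 4 2,6-dihydroxy-4-methoxy-3-methylbenzaldehyde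
Conditions: Me2SO4 (1.0 equiv), K2CO3 (1.0 equiv), acetone, rt
Reagents that add atoms: dimethyl sulfate, COS(=O)(=O)OC
Why: In this Williamson etherification the hydroxyl para to the formyl group is the only one not hydrogen-bonded to the carbonyl and is the most acidic, so one equivalent of methylating agent should etherify it alone, as is usual for 2,4,6-trihydroxyaryl carbonyl compounds.

**Step 3**
Reactants: 4 2,6-dihydroxy-4-methoxy-3-methylbenzaldehyde; 5 3-methylbut-2-enoic acid
Product: 7 7-hydroxy-5-methoxy-2,2,6-trimethyl-4-oxochromane-8-carbaldehyde, via aryl enone 6 (not isolated)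
Conditions: P2O5, MeSO3H, 60 °C
Reagents that add atoms: none
Why: Friedel–Crafts acylation at the single free ring carbon followed by intramolecular oxa-Michael addition is the standard chromanone annulation of phloroglucinols, and because the acyl group of enone 6 has the methyl ether on one side the pyranone ring can close only through the hydroxyl between the acyl and formyl carbons, which places the formyl group at C8 and the methyl group at C6.

**Step 4**
Reactants: 7 7-hydroxy-5-methoxy-2,2,6-trimethyl-4-oxochromane-8-carbaldehyde
Product: 8 7-(benzyloxy)-5-methoxy-2,2,6-trimethyl-4-oxochromane-8-carbaldehyde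
Conditions: BnBr, K2CO3, DMF, 50 °C
Reagents that add atoms: benzyl bromide, BrCc1ccccc1
Why: Williamson benzylation of the one remaining phenol (chelated to the aldehyde, hence DMF and gentle heating) carries no risk of scrambling, since a retro-oxa-Michael opening could reclose only through the same oxygen.

**Step 5**
Reactants: 8 7-(benzyloxy)-5-methoxy-2,2,6-trimethyl-4-oxochromane-8-carbaldehyde
Product: 9 7-(benzyloxy)-8-(hydroxymethyl)-5-methoxy-2,2,6-trimethylchroman-4-one
Conditions: NaBH4, THF–MeOH, −20 °C
Reagents that add atoms: none
Why: NaBH4 at low temperature should reduce the aldehyde chemoselectively, the chromanone carbonyl being a hindered vinylogous ester deactivated by three oxygen donors.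

**Step 6**
Reactants: 9 7-(benzyloxy)-8-(hydroxymethyl)-5-methoxy-2,2,6-trimethylchroman-4-one
Product: 10 7-(benzyloxy)-8-(bromomethyl)-5-methoxy-2,2,6-trimethylchroman-4-one
Conditions: CBr4, PPh3, CH2Cl2, 0 °C; used at once without chromatography
Reagents that add atoms: carbon tetrabromide, BrC(Br)(Br)Br
Why: The Appel reaction converts the electron-rich benzylic alcohol into the bromide under neutral conditions that spare the benzyl ether, and since every ring carbon is substituted the bromide cannot alkylate itself.

**Step 7**
Reactants: 11 2-chloro-1,1-dimethoxyethane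
Product: 13 tributyl(methoxyethynyl)stannane, via lithium methoxyacetylide 12 (not isolated)
Conditions: LiNEt2 (3.1 equiv, from Et2NH and n-BuLi), THF, 0 °C; then Bu3SnCl, −78 °C to rt; distillation
Reagents that add atoms: tributyltin chloride, CCCC[Sn](Cl)(CCCC)CCCC
Why: Three equivalents of the amide base effect elimination of methanol and of HCl and then deprotonation to lithium methoxyacetylide 12, which is stannylated on carbon, the established route to 1-alkoxy-2-stannylacetylenes.

**Step 8**
Reactants: 10 7-(benzyloxy)-8-(bromomethyl)-5-methoxy-2,2,6-trimethylchroman-4-one; 13 tributyl(methoxyethynyl)stannane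
Product: 14 7-(benzyloxy)-5-methoxy-8-(3-methoxyprop-2-yn-1-yl)-2,2,6-trimethylchroman-4-one
Conditions: Pd2(dba)3 (2.5 mol %), tri(2-furyl)phosphine (10 mol %), THF, 50 °C; aq KF work-up; Et3N-deactivated silica
Reagents that add atoms: none
Why: In this Stille coupling benzylic bromides add readily to zerovalent palladium and the alkynyl group is the fastest to transfer from tin, while the neutral conditions tolerate the chromanone carbonyl (which a lithium acetylide could attack) and the acid-sensitive ynol ether.

**Step 9**
Reactants: 15 1-ethoxyprop-1-yne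
Product: 16 3-ethoxy-2-methylcyclobut-2-en-1-one
Conditions: ketene (by cracking diketene), CH2Cl2, 0 °C to rt
Reagents that add atoms: ketene, C=C=O
Why: [2+2] cycloaddition of ketene to the ynol ether joins the nucleophilic methyl-bearing alkyne carbon to the ketene carbonyl carbon and gives the 3-alkoxycyclobutenone directly, a known reaction of 1-alkoxyalkynes.

**Step 10**
Reactants: 14 7-(benzyloxy)-5-methoxy-8-(3-methoxyprop-2-yn-1-yl)-2,2,6-trimethylchroman-4-one; 16 3-ethoxy-2-methylcyclobut-2-en-1-one
Product: 21 7-(benzyloxy)-8-[(4-ethoxy-6-hydroxy-2-methoxy-3-methylphenyl)methyl]-5-methoxy-2,2,6-trimethylchroman-4-one, via vinylketene 17 (not isolated), via vinylcyclobutenone 18 (not isolated), via dienylketene 19 (not isolated), via cyclohexadienone 20 (not isolated)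
Conditions: 16 (2 equiv), toluene, sealed tube, 110 °C then 140 °C; then K2CO3, MeOH, rt
Reagents that add atoms: none
Why: On heating, 16 undergoes 4π-electrocyclic ring opening to vinylketene 17, whose ketene C=C adds across the triple bond of 14 in a [2+2] cycloaddition to give 18 (new bonds C2'–C3' and C4'–C5'). Cyclobutenone 18 opens in turn to dienylketene 19, which closes ring A by a thermal disrotatory 6π-electrocyclisation (C1'–C2') to dienone 20, and tautomerisation gives the phenol. The closest known reaction is the Danheiser benzannulation of cyclobutenones with 1-alkoxyalkynes, which gives resorcinol monoethers. No stereocentre remains in the product, since the quaternary carbon of 18 is racemic and is lost when that ring opens. The selectivity needed is the regiochemistry of the [2+2] step, and it is secured by the oxygen-polarised ynol ether, whose nucleophilic carbon (the one bearing the CH2 bridge) bonds to the ketene carbonyl carbon, so that the bridge ends ortho and the methoxy group meta to the new hydroxyl and all six positions of ring A are fixed. A methyl ynol ether cannot fragment to a ketene by retro-ene reaction at these temperatures, whereas the 3-ethoxy group stabilises 16 and is the reason for the higher temperature; the basic work-up cleaves any aryl ester formed from the phenol and excess vinylketene.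

**Step 11**
Reactants: 21 7-(benzyloxy)-8-[(4-ethoxy-6-hydroxy-2-methoxy-3-methylphenyl)methyl]-5-methoxy-2,2,6-trimethylchroman-4-one; 22 isobutyryl chloride
Product: 23 7-(benzyloxy)-8-{[4-ethoxy-2-hydroxy-6-methoxy-5-methyl-3-(2-methylpropanoyl)phenyl]methyl}-5-methoxy-2,2,6-trimethylchroman-4-one
Conditions: TiCl4, CH2Cl2, −78 to −20 °C
Reagents that add atoms: none
Why: Friedel–Crafts acylation ortho to the phenol through its titanium phenoxide occurs at C1', the only unsubstituted carbon of the two oxygenated rings (flanked by the hydroxyl and ethoxy groups and para to the methoxy group), and should be fast enough at low temperature for the benzyl and methyl ethers to survive.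

**Step 12**
Reactants: 23 7-(benzyloxy)-8-{[4-ethoxy-2-hydroxy-6-methoxy-5-methyl-3-(2-methylpropanoyl)phenyl]methyl}-5-methoxy-2,2,6-trimethylchroman-4-one
Product: 24 mallopallidol, 8-{[2,4-dihydroxy-6-methoxy-5-methyl-3-(2-methylpropanoyl)phenyl]methyl}-5,7-dihydroxy-2,2,6-trimethylchroman-4-one
Conditions: BCl3, pentamethylbenzene, CH2Cl2, −78 to 0 °C; MeOH quench
Reagents that add atoms: none
Why: In this chelation-controlled ether cleavage BCl3 removes the benzyl ether outright (its cation is trapped by pentamethylbenzene) and, through six-membered boron chelates with the two aryl ketones, the ethyl ether at C6' and the methyl ether at C5, while the C4' methyl ether, para to the ketone and unable to chelate, should persist at low temperature.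

**Compound list**

1 | 2,4,6-trihydroxytoluene | Cc1c(O)cc(O)cc1O | starting material
2 | [(2,4,6-trihydroxy-3-methylphenyl)methylidene]dimethylammonium chloride | C[N+](C)=Cc1c(O)cc(O)c(C)c1O.[Cl-] | intermediate
3 | 2,4,6-trihydroxy-3-methylbenzaldehyde | O=Cc1c(O)cc(O)c(C)c1O | intermediate
4 | 2,6-dihydroxy-4-methoxy-3-methylbenzaldehyde | O=Cc1c(O)cc(OC)c(C)c1O | intermediate
5 | 3-methylbut-2-enoic acid | CC(C)=CC(=O)O | starting material
6 | 2,6-dihydroxy-4-methoxy-3-methyl-5-(3-methylbut-2-enoyl)benzaldehyde | O=Cc1c(O)c(C(=O)C=C(C)C)c(OC)c(C)c1O | intermediate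
7 | 7-hydroxy-5-methoxy-2,2,6-trimethyl-4-oxochromane-8-carbaldehyde | O=Cc1c(O)c(C)c(OC)c2c1OC(C)(C)CC2=O | intermediate
8 | 7-(benzyloxy)-5-methoxy-2,2,6-trimethyl-4-oxochromane-8-carbaldehyde | O=Cc1c(OCc2ccccc2)c(C)c(OC)c2c1OC(C)(C)CC2=O | intermediate
9 | 7-(benzyloxy)-8-(hydroxymethyl)-5-methoxy-2,2,6-trimethylchroman-4-one | OCc1c(OCc2ccccc2)c(C)c(OC)c2c1OC(C)(C)CC2=O | intermediate
10 | 7-(benzyloxy)-8-(bromomethyl)-5-methoxy-2,2,6-trimethylchroman-4-one | BrCc1c(OCc2ccccc2)c(C)c(OC)c2c1OC(C)(C)CC2=O | intermediate
11 | 2-chloro-1,1-dimethoxyethane | COC(CCl)OC | starting material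
12 | lithium methoxyacetylide | [Li]C#COC | intermediate
13 | tributyl(methoxyethynyl)stannane | CCCC[Sn](CCCC)(CCCC)C#COC | intermediate
14 | 7-(benzyloxy)-5-methoxy-8-(3-methoxyprop-2-yn-1-yl)-2,2,6-trimethylchroman-4-one | COC#CCc1c(OCc2ccccc2)c(C)c(OC)c2c1OC(C)(C)CC2=O | intermediate
15 | 1-ethoxyprop-1-yne | CCOC#CC | starting material
16 | 3-ethoxy-2-methylcyclobut-2-en-1-one | CCOC1=C(C)C(=O)C1 | intermediate
17 | 3-ethoxy-2-methylbuta-1,3-dien-1-one (vinylketene) | C=C(OCC)C(C)=C=O | intermediate
18 | racemic 2-(ring B methyl)-4-(1-ethoxyvinyl)-3-methoxy-4-methylcyclobut-2-en-1-one, ring B = 7-(benzyloxy)-5-methoxy-2,2,6-trimethyl-4-oxochroman-8-yl | O=C1C(Cc2c(OCc3ccccc3)c(C)c(OC)c3c2OC(C)(C)CC3=O)=C(OC)C1(C)C(=C)OCC | intermediate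
19 | 2-(ring B methyl)-5-ethoxy-3-methoxy-4-methylhexa-1,3,5-trien-1-one, ketene carbon and ethoxyvinyl group cis on the central double bond | O=C=C(Cc1c(OCc2ccccc2)c(C)c(OC)c2c1OC(C)(C)CC2=O)/C(OC)=C(C)\C(=C)OCC | intermediate
20 | 2-(ring B methyl)-5-ethoxy-3-methoxy-4-methylcyclohexa-2,4-dien-1-one | O=C1CC(OCC)=C(C)C(OC)=C1Cc1c(OCc2ccccc2)c(C)c(OC)c2c1OC(C)(C)CC2=O | intermediate
21 | 7-(benzyloxy)-8-[(4-ethoxy-6-hydroxy-2-methoxy-3-methylphenyl)methyl]-5-methoxy-2,2,6-trimethylchroman-4-one | COc1c(C)c(OCC)cc(O)c1Cc1c(OCc2ccccc2)c(C)c(OC)c2c1OC(C)(C)CC2=O | intermediate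
22 | isobutyryl chloride | CC(C)C(Cl)=O | starting material
23 | 7-(benzyloxy)-8-{[4-ethoxy-2-hydroxy-6-methoxy-5-methyl-3-(2-methylpropanoyl)phenyl]methyl}-5-methoxy-2,2,6-trimethylchroman-4-one | COc1c(C)c(OCC)c(C(=O)C(C)C)c(O)c1Cc1c(OCc2ccccc2)c(C)c(OC)c2c1OC(C)(C)CC2=O | intermediate
24 | mallopallidol | COc1c(C)c(O)c(C(=O)C(C)C)c(O)c1Cc1c(O)c(C)c(O)c2c1OC(C)(C)CC2=O | target

**Step count**

Total: 12 steps. Longest linear sequence: 10 steps (steps 1–6, 8, 10, 11, 12, from 2,4,6-trihydroxytoluene).

**Steps most likely to fail**

Step 10. The ethoxy-stabilised cyclobutenone may open only at temperatures at which the ynol ether is consumed by oligomerisation, or the vinylketene may dimerise before it is intercepted. The fallback generates the same vinylketene 17 at room temperature by a photochemical Wolff rearrangement instead of a cyclobutenone opening; it sets out from 14 and returns to the route at 21. 1-Ethoxyvinyllithium (ethyl vinyl ether, t-BuLi, THF) would be acylated with N-methoxy-N-methylpropanamide to give 2-ethoxypent-1-en-3-one F1. LiN(SiMe3)2 and 2,2,2-trifluoroethyl trifluoroacetate would then give the racemic trifluoroacetyl ketone 2-ethoxy-6,6,6-trifluoro-4-methylhex-1-ene-3,5-dione F2, and MsN3/Et3N would convert it by detrifluoroacetylative diazo transfer into 4-diazo-2-ethoxypent-1-en-3-one F3. Irradiation of F3 together with 14 (300 nm, CH2Cl2, rt), followed by warming to 80 °C, should lead through 17, 18, 19 and 20 to 21.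

Step 3. The formyl group may deactivate the ring so far that the acylation stalls, or the aldehyde may be lost in the strong acid by deformylation or condensation. The fallback builds the pyranone ring before the formyl group is introduced; it sets out from 1 and returns at 8. Compounds 1 and 5 in P2O5/MeSO3H would give 5,7-dihydroxy-2,2,6-trimethylchroman-4-one F4, now without control over which hydroxyl closes the ring, so that it would have to be separated from 5,7-dihydroxy-2,2,8-trimethylchroman-4-one F5. BnBr/K2CO3 (one equivalent, acetone) would etherify the non-chelated 7-hydroxyl to give 7-(benzyloxy)-5-hydroxy-2,2,6-trimethylchroman-4-one F6. Vilsmeier–Haack formylation at C8, the only free ring carbon and para to the free 5-hydroxyl, would give 7-(benzyloxy)-5-hydroxy-2,2,6-trimethyl-4-oxochromane-8-carbaldehyde F7, and MeI/K2CO3 in DMF at 60 °C would methylate the chelated 5-hydroxyl to give 8.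

Step 8. The very electron-rich benzylic bromide may ionise or hydrolyse before oxidative addition, or the ynol ether may be hydrated during isolation. The fallback replaces the catalytic cross-coupling by an uncatalysed SN2 alkylation; it sets out from 10 and returns at 14. Lithium methoxyacetylide 12, made from 11 with LiN(i-Pr)2 so that the amine released is too hindered to attack the bromide, would be alkylated by 10 in THF/DMPU at −78 °C. The chromanone carbonyl, a vinylogous ester flanked by the 5-methoxy group, is expected to react more slowly than the benzylic displacement.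

**Further compounds**

F1 | step 10 | 2-ethoxypent-1-en-3-one | CCC(=O)C(=C)OCC
F2 | step 10 | racemic 2-ethoxy-6,6,6-trifluoro-4-methylhex-1-ene-3,5-dione | C=C(OCC)C(=O)C(C)C(=O)C(F)(F)F
F3 | step 10 | 4-diazo-2-ethoxypent-1-en-3-one | C=C(OCC)C(=O)C(C)=[N+]=[N-]
F4 | step 3 | 5,7-dihydroxy-2,2,6-trimethylchroman-4-one | Cc1c(O)cc2c(c1O)C(=O)CC(C)(C)O2
F5 | step 3 | 5,7-dihydroxy-2,2,8-trimethylchroman-4-one | Cc1c(O)cc(O)c2c1OC(C)(C)CC2=O
F6 | step 3 | 7-(benzyloxy)-5-hydroxy-2,2,6-trimethylchroman-4-one | Cc1c(OCc2ccccc2)cc2c(c1O)C(=O)CC(C)(C)O2
F7 | step 3 | 7-(benzyloxy)-5-hydroxy-2,2,6-trimethyl-4-oxochromane-8-carbaldehyde | O=Cc1c(OCc2ccccc2)c(C)c(O)c2c1OC(C)(C)CC2=O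
F0 | step 8 | none | none
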